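**Plan**

- Ring D is numbered C1 (on the CH that carries the 2,4-dioxyphenyl group), C2 (O), C3, C4 (O), C5, C6 (on the bridging methine). It is a resorcinol fused to the seven-membered ring through the adjacent carbons C1/C6 with its oxygens meta, so it maps onto an ethynyl group (C5–C6), a methoxyalkyne (C1–C2) and an external alkoxyalkyne (C3–C4).
- Retrosynthesis cuts C1–C6 (which also opens the seven-membered ring), C2–C3 and C4–C5, giving diyne 29 and ethoxyethyne.
- The methoxyalkyne goes back to a methyl ester (CH2–CO2Me to C≡C–OMe), the arm to a benzylic bromide, a boryl acrylate and an arylboronic acid, the ethynyl group to a ring ester, and both dihydrofurans to carbene C–H insertions into the two 4-methoxybenzyl ethers of a 2,6-dibromo-3,5-dioxybenzyl core.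
- Forward order: central arene, diaryl dihydrofuran, ester-bearing dihydrofuran, ethynyl group, arm, methoxyalkyne, then ring D and the seven-membered ring in one step, then the eight phenols.
- Stereochemistry: C3 and C6 of the bis-dihydrofuran come from two chiral dirhodium catalysts, C5 and C2 are brought to trans by base and acid equilibration, and the arm stereocentre comes from a rhodium/BINAP conjugate arylation. The key step creates no stereocentre.

Key step: step 17

Assumption: the facial preferences of Rh2(R-PTAD)4, Rh2(S-PTTL)4 and the rhodium/(R)-BINAP catalyst are taken to be those drawn; a catalyst that favoured the other face would be replaced by its mirror image.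

**Route**

Step 1
Reactants: 1 3,5-dihydroxybenzyl alcohol; 2 4-methoxybenzyl chloride (2.1 equiv)
Product: 3 3,5-bis(4-methoxybenzyloxy)benzyl alcohol
Conditions: K2CO3, DMF, 60 °C
Reagents that add atoms: none
Why: Williamson ether synthesis in which carbonate deprotonates only the two phenols, installing the two O–CH2Ar groups whose benzylic carbons later become C2 and C6 of the bis-dihydrofuran.

Step 2
Reactants: 3 3,5-bis(4-methoxybenzyloxy)benzyl alcohol
Product: 4 silyl ether of alcohol 3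
Conditions: TBSCl, imidazole, DMF, rt
Reagents that add atoms: tert-butyldimethylsilyl chloride, CC(C)(C)[Si](C)(C)Cl
Why: Standard silylation of the primary alcohol, so that the organolithium, oxidation and carbene steps meet no O–H bond.

Step 3
Reactants: 4 silyl ether of alcohol 3
Product: 5 2,6-dibromide of silyl ether 4
Conditions: NBS (2.05 equiv), MeCN, 0 °C
Reagents that add atoms: N-bromosuccinimide, O=C1CCC(=O)N1Br
Why: Electrophilic aromatic bromination; the two positions flanking the CH2OSi group are each para to one ether oxygen and ortho to the other, whereas the position between the oxygens is only ortho-activated and shielded, so 2,6-dibromination is expected.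

Step 4
Reactants: 5 2,6-dibromide of silyl ether 4; 6 3,5-dimethoxybenzonitrile
Product: 8 diaryl ketone hydrazone, via N–H ketimine 7 (not isolated)
Conditions: n-BuLi (1.0 equiv), THF, −78 °C; 6, −78 → 0 °C; MeOH; then N2H4·H2O, EtOH, 60 °C
Reagents that add atoms: hydrazine hydrate, NN.O
Why: Mono bromine–lithium exchange, addition of the aryllithium to the nitrile and transimination of the N–H ketimine with hydrazine give the hindered hydrazone without condensing a di-ortho-substituted benzophenone.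

Step 5
Reactants: 8 diaryl ketone hydrazone
Product: 10 cis-2,3-diaryl dihydrobenzofuran bromide (2S,3R), via diaryldiazomethane 9 (not isolated)
Conditions: MnO2, CH2Cl2, 0 °C; filtration; Rh2(R-PTAD)4 (1 mol%), CH2Cl2, −20 °C → rt
Reagents that add atoms: none
Why: Oxidation of the hydrazone to the diazo compound and enantioselective intramolecular 1,5 C–H insertion of the donor/donor rhodium carbene into the benzylic C–H of the neighbouring 4-methoxybenzyl ether; the concerted insertion sets C3 (R) under catalyst control and places the two aryl groups cis.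

Step 6
Reactants: 10 cis-2,3-diaryl dihydrobenzofuran bromide; 11 dimethyl oxalate (3 equiv)
Product: 12 aryl α-keto ester
Conditions: n-BuLi (1.1 equiv), THF, −78 °C; cannulation into 11, THF, −78 °C
Reagents that add atoms: none
Why: Bromine–lithium exchange outruns deprotonation of the ring C–H bonds at −78 °C, and inverse addition to excess oxalate stops at the keto ester (acylation of an aryllithium).

Step 7
Reactants: 12 aryl α-keto ester
Product: 14 aryl diazoacetate, via tosylhydrazone 13 (not isolated)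
Conditions: TsNHNH2, MeOH, 50 °C; solvent exchange; DBU, CH2Cl2, rt
Reagents that add atoms: 4-methylbenzenesulfonohydrazide, Cc1ccc(S(=O)(=O)NN)cc1
Why: Condensation of the electrophilic keto group with the sulfonyl hydrazide and base-induced loss of sulfinate (Bamford–Stevens type) is a standard entry to aryl diazoacetates.

Step 8
Reactants: 14 aryl diazoacetate
Product: 16 trans ester of the bis-dihydrofuran (5R,6R), via cis ester 15 (not isolated)
Conditions: Rh2(S-PTTL)4 (1 mol%), toluene, −60 °C; then NaOMe, MeOH, rt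
Reagents that add atoms: none
Why: Enantioselective 1,5 C–H insertion of the donor/acceptor rhodium carbene into the remaining 4-methoxybenzyl ether gives the cis 2-aryl-3-carboxylate with C6 (R) set by the catalyst, and methoxide then epimerises the acidic C5 to the more stable trans ester; ring opening of the enolate is disfavoured because it is the reverse of a 5-endo-trig closure.

Step 9
Reactants: 16 trans ester of the bis-dihydrofuran; 17 dimethyl (1-diazo-2-oxopropyl)phosphonate
Product: 19 5-ethynyl bis-dihydrofuran, via aldehyde 18 (not isolated)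
Conditions: i-Bu2AlH (1.2 equiv), CH2Cl2, −78 °C; MeOH; then 17, K2CO3, MeOH, 0 °C → rt
Reagents that add atoms: none
Why: Low-temperature hydride reduction stops at the aldehyde level and Seyferth–Gilbert homologation with the Ohira–Bestmann reagent converts the aldehyde into the terminal alkyne in the same flask; any epimerisation of the aldehyde under carbonate leads back to the favoured trans isomer.

Step 10
Reactants: 19 5-ethynyl bis-dihydrofuran
Product: 20 C-silylated alkyne
Conditions: n-BuLi, THF, −78 °C; TIPSOTf, −78 → 0 °C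
Reagents that add atoms: triisopropylsilyl trifluoromethanesulfonate, CC(C)[Si](C(C)C)(C(C)C)OS(=O)(=O)C(F)(F)F
Why: Deprotonation of the terminal alkyne (the most acidic C–H) and C-silylation; the bulky silyl group keeps the alkyne out of the palladium and rhodium steps that follow and is stable to acid.

Step 11
Reactants: 20 C-silylated alkyne
Product: 21 all-trans benzylic alcohol
Conditions: CF3CO2H/CH2Cl2/H2O (10:88:2), 0 °C → rt
Reagents that add atoms: none
Why: Aqueous acid cleaves the primary silyl ether and reversibly ionises the C2–O bond of the 2-(4-methoxyphenyl)dihydrofuran to a 4-methoxybenzylic cation (acid epimerisation of a benzylic ether); reclosure by the phenol under thermodynamic control gives the 2,3-trans ring, so C2 becomes R while C3, C5 and C6 are untouched.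

Step 12
Reactants: 21 all-trans benzylic alcohol
Product: 22 benzylic bromide
Conditions: CBr4, PPh3, CH2Cl2, 0 °C
Reagents that add atoms: carbon tetrabromide, BrC(Br)(Br)Br
Why: Appel reaction of the primary benzylic alcohol under neutral conditions.

Step 13
Reactants: 22 benzylic bromide; 23 methyl (E)-3-(pinacolboryl)acrylate
Product: 24 (E)-γ-aryl enoate
Conditions: PdCl2(dppf) (5 mol%), K2CO3, THF/H2O (10:1), 60 °C
Reagents that add atoms: none
Why: Suzuki–Miyaura sp3–sp2 coupling of a benzylic bromide with an alkenylboronate keeps the alkene geometry; the mild base and the twisted 2,6-disubstituted arene disfavour migration of the double bond into conjugation.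

Step 14
Reactants: 24 (E)-γ-aryl enoate; 25 (2,4-dimethoxyphenyl)boronic acid (3 equiv)
Product: 26 β-aryl ester (3S)
Conditions: [Rh(OH)((R)-BINAP)]2 (3 mol% Rh), 1,4-dioxane/H2O (10:1), 50 °C
Reagents that add atoms: none
Why: Hayashi–Miyaura reaction, in which the aryl–rhodium species formed by transmetalation adds to the β-carbon of the enoate from the face selected by the chiral bisphosphine and protonation releases the ester; the new stereocentre is set by the ligand.

Step 15
Reactants: 26 β-aryl ester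
Product: 28 methoxyalkyne, via ketene acetal phosphate 27 (not isolated)
Conditions: LiN(i-Pr)2, THF/DMPU, −78 °C; ClP(O)(OEt)2; then t-BuLi (2.2 equiv), −100 → −78 °C
Reagents that add atoms: none
Why: O-Phosphorylation of the ester enolate and β-elimination of phosphate with tert-butyllithium at very low temperature is the known conversion of an alkanoate into a 1-alkoxyalkyne; the stereocentre is β to the carbonyl and never part of an enolate.

Step 16
Reactants: 28 methoxyalkyne
Product: 29 diyne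
Conditions: Bu4NF, THF, 0 °C → rt
Reagents that add atoms: none
Why: Fluoride-induced cleavage of the C(sp)–Si bond; alkynyl alkyl ethers are stable to fluoride and base.

Step 17
Reactants: 29 diyne; 30 ethoxyethyne
Product: 31 cycloadduct with seven methyl ethers and one ethyl ether
Conditions: [Rh(cod)2]BF4/(R)-BINAP (10 mol%, pre-treated with H2, then Ar), CH2Cl2, rt, 30 added by syringe pump until 29 is consumed
Reagents that add atoms: none
Why: Monovalent rhodium couples two of the alkynes oxidatively to a rhodacyclopentadiene, the third alkyne inserts and reductive elimination closes the benzene ring, a (2+2+2) cycloaddition of a tethered diyne with a monoyne that is known for alkynyl ethers and for benzo-fused seven-membered rings. Ring D closes through C2–C3 and C4–C5 to ethoxyethyne, and the seven-membered carbocycle closes through C1–C6 between the two internal alkyne carbons, which the rigid arene in the five-atom tether holds close. No stereocentre is formed, and the five existing ones are sp3 carbons outside the reacting π-systems. The step needs regioselectivity: the nucleophilic CH terminus of ethoxyethyne should bond to the methoxy-bearing terminus and its oxygen-bearing carbon to the unsubstituted terminus, a head-to-tail pairing of two ynol ethers that also keeps the alkoxy groups apart and gives the meta-dioxygenated ring. The reaction is a pure addition of one molecule of 30 to 29 in which every atom of both partners ends up in 31, and dosing 30 slowly keeps its concentration low and limits its self-trimerisation.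

Step 18
Reactants: 31 cycloadduct with seven methyl ethers and one ethyl ether
Product: 32 target CNP0154047.1
Conditions: BBr3 (20 equiv), CH2Cl2, −78 °C → rt; then H2O
Reagents that add atoms: none
Why: Lewis acid dealkylation of all seven aryl methyl ethers and the aryl ethyl ether; the trans dihydrobenzofurans are the thermodynamic isomers and the other stereocentres cannot ionise, so the configuration is kept.

**Compound list**

Abbreviations in names: PMB = 4-methoxybenzyl; TBS = tert-butyldimethylsilyl; TIPS = triisopropylsilyl; BDF = 2,3,5,6-tetrahydrobenzo[1,2-b:5,4-b']difuran (O1, C2, C3, C3a, C4, C4a, C5, C6, O7, C7a, C8, C8a).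

1 | 3,5-dihydroxybenzyl alcohol | OCc1cc(O)cc(O)c1 | starting material
2 | 4-methoxybenzyl chloride | COc1ccc(CCl)cc1 | starting material
3 | 3,5-bis(4-methoxybenzyloxy)benzyl alcohol | OCc1cc(OCc2ccc(OC)cc2)cc(OCc2ccc(OC)cc2)c1 | intermediate
4 | tert-butyl[3,5-bis(4-methoxybenzyloxy)benzyloxy]dimethylsilane | CC(C)(C)[Si](C)(C)OCc1cc(OCc2ccc(OC)cc2)cc(OCc2ccc(OC)cc2)c1 | intermediate
5 | tert-butyl[2,6-dibromo-3,5-bis(4-methoxybenzyloxy)benzyloxy]dimethylsilane | CC(C)(C)[Si](C)(C)OCc1c(Br)c(OCc2ccc(OC)cc2)cc(OCc2ccc(OC)cc2)c1Br | intermediate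
6 | 3,5-dimethoxybenzonitrile | COc1cc(OC)cc(C#N)c1 | starting material
7 | [3-bromo-2-(TBSO-methyl)-4,6-bis(PMB-oxy)phenyl](3,5-dimethoxyphenyl)methanimine | CC(C)(C)[Si](C)(C)OCc1c(Br)c(OCc2ccc(OC)cc2)cc(OCc2ccc(OC)cc2)c1C(=N)c1cc(OC)cc(OC)c1 | intermediate (not isolated)
8 | hydrazone of [3-bromo-2-(TBSO-methyl)-4,6-bis(PMB-oxy)phenyl](3,5-dimethoxyphenyl)methanone | CC(C)(C)[Si](C)(C)OCc1c(Br)c(OCc2ccc(OC)cc2)cc(OCc2ccc(OC)cc2)c1C(=NN)c1cc(OC)cc(OC)c1 | intermediate
9 | [3-bromo-2-(TBSO-methyl)-4,6-bis(PMB-oxy)phenyl](3,5-dimethoxyphenyl)diazomethane | CC(C)(C)[Si](C)(C)OCc1c(Br)c(OCc2ccc(OC)cc2)cc(OCc2ccc(OC)cc2)c1C(=[N+]=[N-])c1cc(OC)cc(OC)c1 | intermediate (not isolated)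
10 | (2S,3R)-5-bromo-4-(TBSO-methyl)-3-(3,5-dimethoxyphenyl)-6-(PMB-oxy)-2-(4-methoxyphenyl)-2,3-dihydro-1-benzofuran (2,3-cis) | COc1ccc([C@H]2Oc3cc(OCc4ccc(OC)cc4)c(Br)c(CO[Si](C)(C)C(C)(C)C)c3[C@H]2c2cc(OC)cc(OC)c2)cc1 | intermediate
11 | dimethyl oxalate | COC(=O)C(=O)OC | starting material
12 | methyl 2-oxo-2-[(2S,3R)-4-(TBSO-methyl)-3-(3,5-dimethoxyphenyl)-6-(PMB-oxy)-2-(4-methoxyphenyl)-2,3-dihydro-1-benzofuran-5-yl]acetate | COc1ccc([C@H]2Oc3cc(OCc4ccc(OC)cc4)c(C(=O)C(=O)OC)c(CO[Si](C)(C)C(C)(C)C)c3[C@H]2c2cc(OC)cc(OC)c2)cc1 | intermediate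
13 | N-tosylhydrazone of keto ester 12 | COc1ccc([C@H]2Oc3cc(OCc4ccc(OC)cc4)c(C(=NNS(=O)(=O)c4ccc(C)cc4)C(=O)OC)c(CO[Si](C)(C)C(C)(C)C)c3[C@H]2c2cc(OC)cc(OC)c2)cc1 | intermediate (not isolated)
14 | methyl 2-diazo-2-[(2S,3R)-4-(TBSO-methyl)-3-(3,5-dimethoxyphenyl)-6-(PMB-oxy)-2-(4-methoxyphenyl)-2,3-dihydro-1-benzofuran-5-yl]acetate | COc1ccc([C@H]2Oc3cc(OCc4ccc(OC)cc4)c(C(=[N+]=[N-])C(=O)OC)c(CO[Si](C)(C)C(C)(C)C)c3[C@H]2c2cc(OC)cc(OC)c2)cc1 | intermediate
15 | methyl (2S,3R,5S,6R)-4-(TBSO-methyl)-3-(3,5-dimethoxyphenyl)-2,6-bis(4-methoxyphenyl)-BDF-5-carboxylate (2,3-cis, 5,6-cis) | COc1ccc([C@H]2Oc3cc4c([C@H](C(=O)OC)[C@H](c5ccc(OC)cc5)O4)c(CO[Si](C)(C)C(C)(C)C)c3[C@H]2c2cc(OC)cc(OC)c2)cc1 | intermediate (not isolated)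
16 | methyl (2S,3R,5R,6R)-4-(TBSO-methyl)-3-(3,5-dimethoxyphenyl)-2,6-bis(4-methoxyphenyl)-BDF-5-carboxylate (2,3-cis, 5,6-trans) | COc1ccc([C@H]2Oc3cc4c([C@@H](C(=O)OC)[C@H](c5ccc(OC)cc5)O4)c(CO[Si](C)(C)C(C)(C)C)c3[C@H]2c2cc(OC)cc(OC)c2)cc1 | intermediate
17 | dimethyl (1-diazo-2-oxopropyl)phosphonate | CC(=O)C(=[N+]=[N-])P(=O)(OC)OC | starting material
18 | (2S,3R,5R,6R)-4-(TBSO-methyl)-3-(3,5-dimethoxyphenyl)-2,6-bis(4-methoxyphenyl)-BDF-5-carbaldehyde | COc1ccc([C@H]2Oc3cc4c([C@@H](C=O)[C@H](c5ccc(OC)cc5)O4)c(CO[Si](C)(C)C(C)(C)C)c3[C@H]2c2cc(OC)cc(OC)c2)cc1 | intermediate (not isolated)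
19 | (2S,3R,5R,6R)-5-ethynyl-4-(TBSO-methyl)-3-(3,5-dimethoxyphenyl)-2,6-bis(4-methoxyphenyl)-BDF | COc1ccc([C@H]2Oc3cc4c([C@@H](C#C)[C@H](c5ccc(OC)cc5)O4)c(CO[Si](C)(C)C(C)(C)C)c3[C@H]2c2cc(OC)cc(OC)c2)cc1 | intermediate
20 | (2S,3R,5S,6R)-4-(TBSO-methyl)-3-(3,5-dimethoxyphenyl)-2,6-bis(4-methoxyphenyl)-5-[(TIPS)ethynyl]-BDF (2,3-cis, 5,6-trans) | COc1ccc([C@H]2Oc3cc4c([C@@H](C#C[Si](C(C)C)(C(C)C)C(C)C)[C@H](c5ccc(OC)cc5)O4)c(CO[Si](C)(C)C(C)(C)C)c3[C@H]2c2cc(OC)cc(OC)c2)cc1 | intermediate
21 | [(2R,3R,5S,6R)-3-(3,5-dimethoxyphenyl)-2,6-bis(4-methoxyphenyl)-5-[(TIPS)ethynyl]-BDF-4-yl]methanol (2,3-trans, 5,6-trans) | COc1ccc([C@@H]2Oc3cc4c([C@@H](C#C[Si](C(C)C)(C(C)C)C(C)C)[C@H](c5ccc(OC)cc5)O4)c(CO)c3[C@H]2c2cc(OC)cc(OC)c2)cc1 | intermediate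
22 | (2R,3R,5S,6R)-4-(bromomethyl)-3-(3,5-dimethoxyphenyl)-2,6-bis(4-methoxyphenyl)-5-[(TIPS)ethynyl]-BDF | COc1ccc([C@@H]2Oc3cc4c([C@@H](C#C[Si](C(C)C)(C(C)C)C(C)C)[C@H](c5ccc(OC)cc5)O4)c(CBr)c3[C@H]2c2cc(OC)cc(OC)c2)cc1 | intermediate
23 | methyl (E)-3-(4,4,5,5-tetramethyl-1,3,2-dioxaborolan-2-yl)prop-2-enoate | COC(=O)/C=C/B1OC(C)(C)C(C)(C)O1 | starting material
24 | methyl (E)-4-[(2R,3R,5S,6R)-3-(3,5-dimethoxyphenyl)-2,6-bis(4-methoxyphenyl)-5-[(TIPS)ethynyl]-BDF-4-yl]but-2-enoate | COc1ccc([C@@H]2Oc3cc4c([C@@H](C#C[Si](C(C)C)(C(C)C)C(C)C)[C@H](c5ccc(OC)cc5)O4)c(C/C=C/C(=O)OC)c3[C@H]2c2cc(OC)cc(OC)c2)cc1 | intermediate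
25 | (2,4-dimethoxyphenyl)boronic acid | COc1ccc(B(O)O)c(OC)c1 | starting material
26 | methyl (3S)-3-(2,4-dimethoxyphenyl)-4-[(2R,3R,5S,6R)-3-(3,5-dimethoxyphenyl)-2,6-bis(4-methoxyphenyl)-5-[(TIPS)ethynyl]-BDF-4-yl]butanoate | COc1ccc([C@@H]2Oc3cc4c([C@@H](C#C[Si](C(C)C)(C(C)C)C(C)C)[C@H](c5ccc(OC)cc5)O4)c(C[C@H](c5ccc(OC)cc5OC)CC(=O)OC)c3[C@H]2c2cc(OC)cc(OC)c2)cc1 | intermediate
27 | diethyl (3S)-3-(2,4-dimethoxyphenyl)-1-methoxy-4-[(2R,3R,5S,6R)-3-(3,5-dimethoxyphenyl)-2,6-bis(4-methoxyphenyl)-5-[(TIPS)ethynyl]-BDF-4-yl]but-1-en-1-yl phosphate | COc1ccc([C@@H]2Oc3cc4c([C@@H](C#C[Si](C(C)C)(C(C)C)C(C)C)[C@H](c5ccc(OC)cc5)O4)c(C[C@H](c5ccc(OC)cc5OC)C=C(OC)OP(=O)(OCC)OCC)c3[C@H]2c2cc(OC)cc(OC)c2)cc1 | intermediate (not isolated)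
28 | (2R,3R,5S,6R)-4-[(2S)-2-(2,4-dimethoxyphenyl)-4-methoxybut-3-yn-1-yl]-3-(3,5-dimethoxyphenyl)-2,6-bis(4-methoxyphenyl)-5-[(TIPS)ethynyl]-BDF | COc1ccc([C@@H]2Oc3cc4c([C@@H](C#C[Si](C(C)C)(C(C)C)C(C)C)[C@H](c5ccc(OC)cc5)O4)c(C[C@H](c5ccc(OC)cc5OC)C#COC)c3[C@H]2c2cc(OC)cc(OC)c2)cc1 | intermediate
29 | (2R,3R,5R,6R)-4-[(2S)-2-(2,4-dimethoxyphenyl)-4-methoxybut-3-yn-1-yl]-3-(3,5-dimethoxyphenyl)-5-ethynyl-2,6-bis(4-methoxyphenyl)-BDF | COc1ccc([C@@H]2Oc3cc4c([C@@H](C#C)[C@H](c5ccc(OC)cc5)O4)c(C[C@H](c5ccc(OC)cc5OC)C#COC)c3[C@H]2c2cc(OC)cc(OC)c2)cc1 | intermediate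
30 | ethoxyethyne | CCOC#C | starting material
31 | target skeleton as hepta-O-methyl ether with ethoxy at ring D C4 (methoxy at ring D C2), all five stereocentres R | COc1ccc([C@@H]2Oc3cc4c5c(c3[C@H]2c2cc(OC)cc(OC)c2)C[C@H](c2ccc(OC)cc2OC)c2c(OC)cc(OCC)cc2[C@H]5[C@H](c2ccc(OC)cc2)O4)cc1 | intermediate
32 | CNP0154047.1, the octaphenol, both dihydrobenzofurans trans, all five stereocentres R | Oc1ccc([C@@H]2Oc3cc4c5c(c3[C@H]2c2cc(O)cc(O)c2)C[C@H](c2ccc(O)cc2O)c2c(O)cc(O)cc2[C@H]5[C@H](c2ccc(O)cc2)O4)cc1 | target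

**Step count and risks**

Total steps: 18. Longest linear sequence: 18 steps (1 to 32).

Step 17 is the most likely to fail. Ethoxyethyne may trimerise with itself faster than the medium-ring metallacycle forms, and insertion may lose its head-to-tail orientation and give the ortho-dioxygenated ring. The fallback sets out from diyne 29 and replaces ethoxyethyne by commercial ethynylboronic acid pinacol ester under the same rhodium catalyst or Cp*RuCl(cod). The bulky boryl group does not make the alkyne electron-rich and should end up remote from the methoxy-bearing terminus, giving the ring-D aryl pinacol boronate F1. Oxidation with NaBO3·4H2O in THF/H2O would give the ring-D monophenol heptamethyl ether F2, and BBr3 as in step 18 returns to target 32.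

Step 15 is the second risk. tert-Butyllithium may lithiate the dimethoxyarenes or the benzylic C–H next to the new alkyne, which would erode the arm stereocentre, or the elimination may stall at the phosphate. The fallback sets out from ester 26. LiN(SiMe3)2 (2 equiv) and PhSO2F would give the α-phenylsulfonyl ester F3, and NaH with ClP(O)(OEt)2 its sulfonyl enol phosphate F4. SmI2 in THF/DMPU at −78 °C would then remove sulfinate and phosphate reductively (the sulfone-based alkyne synthesis from β-sulfonyl enol phosphates) and return to methoxyalkyne 28 without any alkyllithium.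

Step 14 is the third risk. The electron-rich, ortho-substituted boronic acid may protodeboronate faster than its aryl group is transferred to the hindered enoate, the double bond may migrate into conjugation with the central arene, or the facial selectivity may be poor. The fallback sets out from enoate 24. Heck arylation with 1-iodo-2,4-dimethoxybenzene (Pd(OAc)2, Ag2CO3, DMF) should give the (E)-β-aryl enoate F5, with the aryl group trans to the ester after syn insertion and syn β-hydride elimination. A CuH-catalysed asymmetric conjugate reduction (Cu(OAc)2, p-tol-BINAP of the appropriate handedness, polymethylhydrosiloxane, t-BuOH) would then set the arm stereocentre by hydride delivery and return to ester 26.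

Further compounds
F1 | step 17 | analogue of 31 with a pinacolboryl group in place of ethoxy at ring D C4 | COc1ccc([C@@H]2Oc3cc4c5c(c3[C@H]2c2cc(OC)cc(OC)c2)C[C@H](c2ccc(OC)cc2OC)c2c(OC)cc(B3OC(C)(C)C(C)(C)O3)cc2[C@H]5[C@H](c2ccc(OC)cc2)O4)cc1
F2 | step 17 | hepta-O-methyl ether of the target with free hydroxyl at ring D C4 | COc1ccc([C@@H]2Oc3cc4c5c(c3[C@H]2c2cc(OC)cc(OC)c2)C[C@H](c2ccc(OC)cc2OC)c2c(OC)cc(O)cc2[C@H]5[C@H](c2ccc(OC)cc2)O4)cc1
F3 | step 15 | methyl (3R)-3-(2,4-dimethoxyphenyl)-2-(phenylsulfonyl)-4-[(2R,3R,5S,6R)-3-(3,5-dimethoxyphenyl)-2,6-bis(4-methoxyphenyl)-5-[(TIPS)ethynyl]-BDF-4-yl]butanoate (C2 epimers; same arrangement at C3 as in 26) | COc1ccc([C@@H]2Oc3cc4c([C@@H](C#C[Si](C(C)C)(C(C)C)C(C)C)[C@H](c5ccc(OC)cc5)O4)c(C[C@H](c5ccc(OC)cc5OC)C(C(=O)OC)S(=O)(=O)c5ccccc5)c3[C@H]2c2cc(OC)cc(OC)c2)cc1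
F4 | step 15 | diethyl (3R)-3-(2,4-dimethoxyphenyl)-1-methoxy-2-(phenylsulfonyl)-4-[(2R,3R,5S,6R)-3-(3,5-dimethoxyphenyl)-2,6-bis(4-methoxyphenyl)-5-[(TIPS)ethynyl]-BDF-4-yl]but-1-en-1-yl phosphate | COc1ccc([C@@H]2Oc3cc4c([C@@H](C#C[Si](C(C)C)(C(C)C)C(C)C)[C@H](c5ccc(OC)cc5)O4)c(C[C@H](c5ccc(OC)cc5OC)C(=C(OC)OP(=O)(OCC)OCC)S(=O)(=O)c5ccccc5)c3[C@H]2c2cc(OC)cc(OC)c2)cc1
F5 | step 14 | methyl (E)-3-(2,4-dimethoxyphenyl)-4-[(2R,3R,5S,6R)-3-(3,5-dimethoxyphenyl)-2,6-bis(4-methoxyphenyl)-5-[(TIPS)ethynyl]-BDF-4-yl]but-2-enoate | COc1ccc([C@@H]2Oc3cc4c([C@@H](C#C[Si](C(C)C)(C(C)C)C(C)C)[C@H](c5ccc(OC)cc5)O4)c(C/C(=C\C(=O)OC)c5ccc(OC)cc5OC)c3[C@H]2c2cc(OC)cc(OC)c2)cc1
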